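**Plan**

- Numbering: C1 (bears ArA = 3-hydroxy-4,5-dimethoxyphenyl), O2, C3, C3a, C4 (bears ArB = 3,4,5-trimethoxyphenyl), O5, C6, C6a. The retrosynthesis frees the phenol (O–Si), cuts both benzylic ether bonds C1–O2 and C4–O5 to an open-chain tetrol, then cuts C1–C6a and C3a–C4.
- Enabling feature: each end of the C3a–C6a bond carries one oxymethylene (C3, C6) and one aryl carbinol carbon (C4, C1). Tying C3 to C6 through a temporary oxygen gives a butenolide (C3 carbonyl, C3a α, C6a β, C6 acetal carbon) that takes C1 as an acyl anion at C6a and C4 as an aldehyde carbon at C3a.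
- Forward: the chain is joined in one pot (dithiane anion, butenolide, aldehyde), the C1 ketone is unmasked, LiAlH4 excises the temporary oxygen, ring 1 (C1, O2, C3, C3a, C6a) and ring 2 (C3a, C4, O5, C6, C6a) close in one operation, and the phenol is desilylated.
- Stereochemistry: C6a is set anti to the menthyloxy group of the (5R)-butenolide and C3a anti to the new dithianyl group. The acetal centre is erased on reduction. C1 and C4 arise when each benzylic cation is captured with its aryl group on the convex face.

Key step: step 5

Assumption: the two benzylic carbinol carbons (C4 after step 5, C1 after step 7) are carried as epimer mixtures because both are ionised in step 8; a triisopropylsilyl ether protects the phenol so that the end game needs no hydrogenolysis next to the benzylic ring ethers.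

**Route**

Step 1
Reactants: 1 furfural
Product: 3 hydroxybutenolide 5-hydroxyfuran-2(5H)-one (racemic), via furfural endoperoxide 2 (not isolated)
Conditions: O2, rose bengal disodium salt (C20H2Cl4I4Na2O5, cat.), MeOH, visible light, 20 °C
Reagents that add atoms: dioxygen, O=O
Why: Sensitised photo-oxygenation of a furan, in which singlet oxygen adds [4+2] across C2/C5, methanol adds to the formyl group of the endoperoxide and fragmentation expels methyl formate to leave the hydroxybutenolide, whose labile hemiacetal carbon is fixed only in step 2.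

Step 2
Reactants: 3 5-hydroxyfuran-2(5H)-one; 4 l-menthol
Product: 5 (5R)-5-(l-menthyloxy)furan-2(5H)-one
Conditions: p-TsOH·H2O (cat.), toluene, reflux with azeotropic removal of water; crystallise from petroleum ether, −20 °C; liquors re-equilibrated with the same acid and recrystallised
Reagents that add atoms: none
Why: Acid-catalysed acetalisation of the pseudo-acid gives both C5 epimers, which interconvert through the ring oxocarbenium ion, and the crystalline (5R) epimer should be drawn out of this equilibrium (crystallisation-induced diastereomer transformation), so C5 is set by the fixed menthyl centres.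

Step 3
Reactants: 6 3-hydroxy-4,5-dimethoxybenzaldehyde
Product: 7 5-(1,3-dithian-2-yl)-2,3-dimethoxyphenol
Conditions: HS(CH2)3SH, BF3·OEt2 (cat.), CH2Cl2, 0 °C to rt
Reagents that add atoms: propane-1,3-dithiol, SCCCS
Why: BF3-catalysed dithioacetalisation of an aromatic aldehyde (first half of Corey–Seebach umpolung), run on the free phenol so that the later silyl ether never meets the Lewis acid.

Step 4
Reactants: 7 5-(1,3-dithian-2-yl)-2,3-dimethoxyphenol
Product: 8 2-[3,4-dimethoxy-5-(triisopropylsilyloxy)phenyl]-1,3-dithiane
Conditions: i-Pr3SiCl, imidazole, DMF, rt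
Reagents that add atoms: chlorotriisopropylsilane, CC(C)[Si](Cl)(C(C)C)C(C)C
Why: Imidazole-promoted silylation of a phenol; the hindered silyl ether should tolerate n-BuLi at −78 °C, LiAlH4 and MsCl/pyridine and is removed at the end by fluoride.

Step 5
Reactants: 8 2-[3,4-dimethoxy-5-(triisopropylsilyloxy)phenyl]-1,3-dithiane; 5 (5R)-5-(l-menthyloxy)furan-2(5H)-one; 9 3,4,5-trimethoxybenzaldehyde
Product: 12 (3S,4R,5R)-4-{2-[3,4-dimethoxy-5-(triisopropylsilyloxy)phenyl]-1,3-dithian-2-yl}-3-[hydroxy(3,4,5-trimethoxyphenyl)methyl]-5-(l-menthyloxy)dihydrofuran-2(3H)-one (both carbinol epimers), via lithiated dithiane 10 (not isolated), via lithium enolate 11 (not isolated)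
Conditions: n-BuLi, THF, −78 °C; then 5, −78 °C; then 9, −78 °C; aq. NH4Cl
Reagents that add atoms: none
Why: Deprotonation gives the sulfur- and aryl-stabilised carbanion 10, a masked ArA acyl anion, which adds 1,4 to the butenolide to form C1–C6a, and the lithium enolate 11 so generated is trapped in the same flask by aldehyde 9 to form C3a–C4 (aldol addition). The closest known reaction type is the tandem conjugate addition–aldol (Michael-initiated three-component coupling) of 2-aryl-2-lithio-1,3-dithianes with 5-alkoxyfuran-2(5H)-ones. No ring is closed; two skeletal C–C bonds and three stereocentres arise. C6a is controlled by the (5R)-menthyloxy acetal carbon, the nucleophile entering the flat butenolide on the face opposite the alkoxy group, and C3a by the new quaternary dithianyl group, which sends the aldehyde to the other enolate face and gives the trans,trans lactone; the carbinol carbon C4 forms as an epimer mixture, tolerated because that carbon is ionised in step 8. The step needs 1,4- rather than 1,2-addition, secured by the soft delocalised anion and the unhindered β-carbon at −78 °C, and aldol capture faster than proton transfer or retro-addition, secured by the low temperature and the reactive, non-enolisable aromatic aldehyde.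

Step 6
Reactants: 12 the dithianyl aldol lactone
Product: 13 (3S,4R,5R)-4-[3,4-dimethoxy-5-(triisopropylsilyloxy)benzoyl]-3-[hydroxy(3,4,5-trimethoxyphenyl)methyl]-5-(l-menthyloxy)dihydrofuran-2(3H)-one
Conditions: Hg(ClO4)2·3H2O, CaCO3, THF/H2O, 0 °C to rt
Reagents that add atoms: water, O
Why: Thiophilic divalent mercury binds both sulfur atoms and water takes their place at the former acyl-anion carbon (mercury-assisted S,S-acetal hydrolysis, the unmasking half of Corey–Seebach umpolung), the CaCO3 buffer sparing the lactone acetal, the silyl ether and the aldol carbinol, while the ring-bound trans arrangement at C6a is the stable one and cannot be eroded by the new ketone.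

Step 7
Reactants: 13 the keto lactone
Product: 14 (2R,3R)-2-{[3,4-dimethoxy-5-(triisopropylsilyloxy)phenyl](hydroxy)methyl}-3-[hydroxy(3,4,5-trimethoxyphenyl)methyl]butane-1,4-diol (carbinol epimers)
Conditions: LiAlH4, THF, 0 °C to rt; aq. KNaC4H4O6 work-up
Reagents that add atoms: none
Why: Hydride reduces the aryl ketone to the C1 carbinol and the lactone carbonyl (C3) to a primary alkoxide, the ring oxygen then leaves onto the acetal carbon, the hemiacetal alkoxide expels menthoxide and the C6 aldehyde is reduced too (LiAlH4 reduction of a ketone and of a γ-alkoxybutyrolactone to a 1,4-diol), so the temporary oxygen bridge and the auxiliary centre vanish while C3a and C6a, no longer α to a carbonyl, are kept and the C1 carbinol forms as an epimer mixture that step 8 makes irrelevant.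

Step 8
Reactants: 14 the tetrol
Product: 16 (1S,3aR,4S,6aR)-1-[3,4-dimethoxy-5-(triisopropylsilyloxy)phenyl]-4-(3,4,5-trimethoxyphenyl)tetrahydro-1H,3H-furo[3,4-c]furan, via bis-benzylic mesylate 15 (not isolated)
Conditions: MsCl (2.2 equiv), pyridine, 0 °C to rt
Reagents that add atoms: none
Why: Sulfonylation turns the two electron-rich benzylic carbinols into mesylates that ionise at once to 4-methoxy-stabilised benzylic cations, each captured 5-exo by the 1,4-related primary hydroxyl (double cyclodehydration of a 1,4-diol through a quinonoid oxocarbenium ion), so both carbinol epimers converge and C1 and C4 are set under kinetic control with each aryl group trans to the neighbouring ring substituent, that is on the convex face of the cis-fused bicycle dictated by C3a and C6a.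

Step 9
Reactants: 16 the silyl-protected furofuran
Product: 17 2,3-dimethoxy-5-[(1S,3aR,4S,6aR)-4-(3,4,5-trimethoxyphenyl)tetrahydro-1H,3H-furo[3,4-c]furan-1-yl]phenol (target)
Conditions: Bu4NF, THF, 0 °C; aq. NH4Cl
Reagents that add atoms: none
Why: Fluoride attacks silicon and releases the phenoxide (silyl ether cleavage driven by the Si–F bond) under non-acidic, non-reductive conditions that leave the two benzylic ether bonds and all four stereocentres untouched.

**Compound list**

1 | furfural | O=Cc1ccco1 | starting material
2 | furfural 2,5-endoperoxide (2,3,7-trioxabicyclo[2.2.1]hept-5-ene-1-carbaldehyde) | O=CC12OOC(C=C1)O2 | intermediate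
3 | 5-hydroxyfuran-2(5H)-one (racemic) | O=C1C=CC(O)O1 | intermediate
4 | l-menthol, (1R,2S,5R)-2-isopropyl-5-methylcyclohexan-1-ol | CC(C)[C@@H]1CC[C@@H](C)C[C@H]1O | starting material
5 | (5R)-5-(l-menthyloxy)furan-2(5H)-one | O=C1C=C[C@H](O[C@@H]2C[C@H](C)CC[C@H]2C(C)C)O1 | intermediate
6 | 3-hydroxy-4,5-dimethoxybenzaldehyde | COc1cc(C=O)cc(O)c1OC | starting material
7 | 5-(1,3-dithian-2-yl)-2,3-dimethoxyphenol | COc1cc(C2SCCCS2)cc(O)c1OC | intermediate
8 | 2-[3,4-dimethoxy-5-(triisopropylsilyloxy)phenyl]-1,3-dithiane | COc1cc(C2SCCCS2)cc(O[Si](C(C)C)(C(C)C)C(C)C)c1OC | intermediate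
9 | 3,4,5-trimethoxybenzaldehyde | COc1cc(C=O)cc(OC)c1OC | starting material
10 | 2-lithio-2-[3,4-dimethoxy-5-(triisopropylsilyloxy)phenyl]-1,3-dithiane | [Li]C1(c2cc(OC)c(OC)c(O[Si](C(C)C)(C(C)C)C(C)C)c2)SCCCS1 | intermediate
11 | lithium enolate of (4R,5R)-4-{2-[3,4-dimethoxy-5-(triisopropylsilyloxy)phenyl]-1,3-dithian-2-yl}-5-(l-menthyloxy)dihydrofuran-2(3H)-one | [Li]OC1=C[C@@H](C2(c3cc(OC)c(OC)c(O[Si](C(C)C)(C(C)C)C(C)C)c3)SCCCS2)[C@H](O[C@@H]2C[C@H](C)CC[C@H]2C(C)C)O1 | intermediate
12 | (3S,4R,5R)-4-{2-[3,4-dimethoxy-5-(triisopropylsilyloxy)phenyl]-1,3-dithian-2-yl}-3-[hydroxy(3,4,5-trimethoxyphenyl)methyl]-5-(l-menthyloxy)dihydrofuran-2(3H)-one, carbinol epimers | O=C1O[C@@H](O[C@@H]2C[C@H](C)CC[C@H]2C(C)C)[C@H](C2(c3cc(OC)c(OC)c(O[Si](C(C)C)(C(C)C)C(C)C)c3)SCCCS2)[C@H]1C(O)c1cc(OC)c(OC)c(OC)c1 | intermediate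
13 | (3S,4R,5R)-4-[3,4-dimethoxy-5-(triisopropylsilyloxy)benzoyl]-3-[hydroxy(3,4,5-trimethoxyphenyl)methyl]-5-(l-menthyloxy)dihydrofuran-2(3H)-one, carbinol epimers | O=C1O[C@@H](O[C@@H]2C[C@H](C)CC[C@H]2C(C)C)[C@H](C(=O)c2cc(OC)c(OC)c(O[Si](C(C)C)(C(C)C)C(C)C)c2)[C@H]1C(O)c1cc(OC)c(OC)c(OC)c1 | intermediate
14 | (2R,3R)-2-{[3,4-dimethoxy-5-(triisopropylsilyloxy)phenyl](hydroxy)methyl}-3-[hydroxy(3,4,5-trimethoxyphenyl)methyl]butane-1,4-diol, carbinol epimers | OC[C@H](C(O)c1cc(OC)c(OC)c(O[Si](C(C)C)(C(C)C)C(C)C)c1)[C@H](CO)C(O)c1cc(OC)c(OC)c(OC)c1 | intermediate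
15 | bis(methanesulfonate) of 14 at the two benzylic hydroxyls | OC[C@H](C(OS(C)(=O)=O)c1cc(OC)c(OC)c(O[Si](C(C)C)(C(C)C)C(C)C)c1)[C@H](CO)C(OS(C)(=O)=O)c1cc(OC)c(OC)c(OC)c1 | intermediate
16 | (1S,3aR,4S,6aR)-1-[3,4-dimethoxy-5-(triisopropylsilyloxy)phenyl]-4-(3,4,5-trimethoxyphenyl)tetrahydro-1H,3H-furo[3,4-c]furan | COc1cc([C@H]2OC[C@H]3[C@@H]2CO[C@@H]3c2cc(OC)c(OC)c(OC)c2)cc(O[Si](C(C)C)(C(C)C)C(C)C)c1OC | intermediate
17 | 2,3-dimethoxy-5-[(1S,3aR,4S,6aR)-4-(3,4,5-trimethoxyphenyl)tetrahydro-1H,3H-furo[3,4-c]furan-1-yl]phenol | COc1cc([C@H]2OC[C@H]3[C@@H]2CO[C@@H]3c2cc(OC)c(OC)c(OC)c2)cc(O)c1OC | target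

**Count**

Total steps: 9. Longest linear sequence: 7 steps (1 → 3 → 5 → 12 → 13 → 14 → 16 → 17; the branch 6 → 7 → 8 → 12 → 17 is equally long).

**Steps most likely to fail**

Step 5. The enolate 11 may be protonated by unreacted dithiane or revert by retro-addition before the aldehyde arrives. The aldol may be reversible on warming, and part of the anion may add 1,2 to the lactone or to the aldehyde. The fallback sets out from 5 and 8 and comes back at 12. The lithiated dithiane 10 would be added to 5 alone and the enolate quenched with NH4Cl, to isolate the conjugate adduct (4R,5R)-4-{2-[3,4-dimethoxy-5-(triisopropylsilyloxy)phenyl]-1,3-dithian-2-yl}-5-(l-menthyloxy)dihydrofuran-2(3H)-one F1. This lactone would then be deprotonated with LiN(i-Pr)2 in THF at −78 °C, where no dithiane is left as a proton source, transmetallated with ZnCl2 if the lithium aldolate reverts, and treated with 9 in a separate directed aldol addition. The dithianyl group should again shield its own face and give 12.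

Step 8. Sulfonylation may go to the primary hydroxyls first, followed by displacement by the benzylic oxygen with retention at C1 and C4; this would carry the carbinol mixture into the product as C1/C4 epimers. The trioxygenated rings also ionise less readily than a simple 4-methoxyphenyl ring. The fallback sets out from 14 and comes back at 16; no compound outside the list is made (F0). Sulfonate activation would be given up for a reversible Brønsted-acid cyclodehydration (10-camphorsulfonic acid, CH2Cl2, 4 Å molecular sieves, 0 °C to rt). Only the benzylic C–O bonds can ionise there, so every carbinol epimer, any 2,5-diaryl ether formed off-path and any epimeric furofuran from the sulfonate route feed the same cations. Compound 16 would be separated and the remaining epimers returned to the same acid, the closure being corrected by equilibration and recycling.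

Step 6. The hindered quaternary S,S-acetal may be unmasked incompletely, or the Lewis-acidic mercury salt may trigger retro-aldol loss or elimination of the benzylic carbinol and exchange at the lactone acetal. The fallback sets out from 12 and comes back at 13. One sulfur would be oxidised with m-CPBA (1 equiv, CH2Cl2, −78 °C) to the mixture of sulfoxide epimers (3S,4R,5R)-4-{2-[3,4-dimethoxy-5-(triisopropylsilyloxy)phenyl]-1-oxido-1,3-dithian-2-yl}-3-[hydroxy(3,4,5-trimethoxyphenyl)methyl]-5-(l-menthyloxy)dihydrofuran-2(3H)-one F2. The monoxide has a sulfenic acid leaving group on an aryl- and thio-stabilised carbon and should hydrolyse in dilute aqueous HClO4/THF at 0 °C to rt to ketone 13 without any thiophilic metal.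

**Further compounds**

F1 | step 5 | (4R,5R)-4-{2-[3,4-dimethoxy-5-(triisopropylsilyloxy)phenyl]-1,3-dithian-2-yl}-5-(l-menthyloxy)dihydrofuran-2(3H)-one | O=C1C[C@@H](C2(c3cc(OC)c(OC)c(O[Si](C(C)C)(C(C)C)C(C)C)c3)SCCCS2)[C@H](O[C@@H]2C[C@H](C)CC[C@H]2C(C)C)O1
F0 | step 8 | none | none
F2 | step 6 | (3S,4R,5R)-4-{2-[3,4-dimethoxy-5-(triisopropylsilyloxy)phenyl]-1-oxido-1,3-dithian-2-yl}-3-[hydroxy(3,4,5-trimethoxyphenyl)methyl]-5-(l-menthyloxy)dihydrofuran-2(3H)-one, sulfoxide and carbinol epimers | O=C1O[C@@H](O[C@@H]2C[C@H](C)CC[C@H]2C(C)C)[C@H](C2(c3cc(OC)c(OC)c(O[Si](C(C)C)(C(C)C)C(C)C)c3)SCCCS2=O)[C@H]1C(O)c1cc(OC)c(OC)c(OC)c1
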